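## The problem

Target 29 is a trans-fused octalin. Throughout, its carbons are numbered C1 (alkene carbon bearing the methyl ester), C2, C3, C4 (ring-fusion CH), C5 (quaternary, methyl and side chain), C6 (CHCl), C7, C8 (CHOH), C9 (ring-fusion carbon with the angular methyl), C10 (CH bearing the formyl carbon C11) and C12 (ester carbon). Ring A is C4–C9, ring B is C9, C10, C1–C4, and β is the face of the C9 methyl group.

Six stereocentres sit on ten ring carbons. Two are quaternary (C5, C9) with syn-diaxial methyl groups, the equatorial 6β-chloride is neopentylic, and the axial 8α-hydroxyl is neopentylic as well. C9 is the natural relay: once fixed, its axial methyl should send reagents to the α face at C8 (oxygen), C4 (hydrogen), C5 (side chain) and C10 (hydrogen), while C6 follows from the C8 oxygen and an inversion.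

Ring B is a polygodial-type unit. The C10 hydrogen is α to the aldehyde and allylic, so the aldehyde must appear last and under neutral conditions. C11 and C12 differ only in oxidation level, and a C11 alcohol beside the C12 ester would lactonise. The tertiary allylic alcohol of the side chain does not survive acid or chlorinating reagents, and the secondary chloride can eliminate or trigger a methyl shift.

The enabling feature is the substitution pattern of ring A. The methylated quaternary C9 is para, and the methylated C5 ortho, to the heteroatom-bearing C6, which is the pattern of a 2,4-dimethylphenol carrying a chain on C4. C10 and C1 of ring B map onto the α-carbon and ketone of a β-keto ester tethered to that phenol.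

## Retrosynthesis

**Aldehyde and side chain (29 ⇐ 28 ⇐ 26 + 27).** The last operation changes only the oxidation level of C11: thioester 28 is reduced to aldehyde 29. Oxidising a C11 alcohol instead would pass through a γ-hydroxy ester that closes to a butenolide with C12. The side-chain alkene is cut next, giving allyl compound 26 and 2-methylbut-3-en-2-ol 27. This removes five carbons and the acid-labile tertiary allylic alcohol from every earlier step. The forward reactions must give an E-selective cross-metathesis and a thioester reduction that leaves the methyl ester alone.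

**Telling C11 from C12 (26 ⇐ 25 ⇐ 24).** Thioester 26 comes from acid 25, and 25 from diester 24, in which C11 is a tert-butyl ester and C12 a methyl ester. Two methyl esters could not be separated by hydride, since the conjugated C12 ester would react first. Acid cleaves the tert-butyl ester and the C8 silyl ether in one step. The forward step must not epimerise C10.

**Ring B (24 ⇐ 22; 20 ⇐ 19 ⇐ 17).** The C1–C12 bond is cut: the ester comes from carbonylation of enol triflate 19, made from β-keto ester 17. The C1=C2 alkene of 24 comes from the C1=C10 alkene of 22 by deprotonation at C2 and protonation at C10. The β-keto ester left by the key step already has C11 on C10 and an oxygen on C1, exactly where a triflate is needed. The alternative, reducing C11 early and forming a C1=C2 triflate from a C1 ketone, needs more redox steps and ends in the lactonising hydroxy ester. The forward step must protonate C10 kinetically from the α face.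

**Chloride (22 ⇐ 21 ⇐ 20).** The C6–Cl bond is cut back to the axial 6α-alcohol 21 (inversion), and 21 to ketone 20. The C6 carbonyl is needed for the C5 alkylation, so the chloride has to come from it. A bulky hydride and the syn-axial C8 silyloxy group should both favour the axial alcohol. The forward reaction must achieve substitution at a neopentylic carbon without ionisation.

**C5 quaternary centre and ring fusion (17 ⇐ 14 + 15).** The C5–allyl bond and the C4–H bond are cut together: reductive alkylation of enone 14 with allyl bromide 15. Hydrogenation followed by enolate alkylation could not tell C5 from C7. The enone with its C5 methyl is what the dearomatised ring provides. Two stereocentres, one quaternary, are removed. The forward step must give trans protonation at C4 and α alkylation at C5, and it must tolerate the β-keto ester.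

**C8 oxygen (14 ⇐ 13 ⇐ 12 ⇐ 11).** The C8–O bond is traced to the α-epoxide 12 of the less substituted enone arm of dienone 11, opened reductively at C7–O to alcohol 13 and silylated to 14. This has to precede the dissolving-metal step, which would otherwise reduce C7=C8 first. A direct conjugate addition of an oxygen nucleophile would be reversible next to the quaternary C9.

**Key disconnection (11 ⇐ 10).** The C9–C10 bond is cut, opening ring B and rearomatising ring A to phenol 10. One oxidative step would turn a flat, achiral phenol into the bicyclic dienone with the quaternary C9, the C6 carbonyl, the C4=C5 enone and the C7=C8 enone, each of which is used later. The forward reaction must attack para (C9) and not ortho (C5), and one enantiotopic face.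

**Phenol precursor (10 ⇐ 7 + 8; 7 ⇐ 6 ⇐ 5 ⇐ 3 ⇐ 2 ⇐ 1).** The C2–C3 bond is cut: benzylic bromide 7 alkylates the dianion of tert-butyl acetoacetate 8. Bromide 7 comes by functional-group changes from 2,6-dimethylbenzoic acid 1. Its carboxyl carbon becomes C3, its methyl groups become those on C5 and C9, and its nitration site becomes C6. The tert-butyl ester is chosen because it has no alkene for the peracid, resists hydroxide and lithium in ammonia, passes the palladium step and is orthogonal to the later methyl ester.

## Roads not taken

**Alternative 1: transannular epoxide–alkene cyclisation.**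
- Cut and key step: the C4–C9 bond. The ten-membered epoxy diene A1 (trans C8–C9 epoxide, (E)-C4=C5 alkene) would be treated with BF3·OEt2. The epoxide opens at tertiary C9, C4 attacks with inversion, and the C5 cation loses a C6 proton to give octalin A2.
- Merits: both rings and the trans fusion arise in one step. A2 already carries the C1=C2 methyl ester and C11 as a protected alcohol, so ring B would need far fewer steps than in the chosen route. That advantage is real.
- Weak points: the hydroxyl of A2 is 8β, cis to the angular methyl, and would have to be inverted at a neopentylic carbinol. C5 ends as an alkene carbon, so the quaternary centre with its side chain and the C6 chloride, the two hardest features of ring A, are still unmade and no carbonyl is left to direct them. A1 is a medium ring with two defined trisubstituted units and a stereocentre, a synthesis of its own.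
- Comparison: the chosen plan sets against the easier ring B the fact that dienone 11 carries the C5 methyl, the C6 carbonyl and the C7=C8 enone, so the densely substituted ring A is handled by reactions with close steroid analogies.

**Alternative 2: epoxide-initiated bicyclisation ended by a β-keto ester.**
- Cut and key step: the C4–C5 and C9–C10 bonds. The acyclic epoxy diene A3 would be opened by MeAlCl2 at the C5–C6 epoxide. The (E)-C4=C9 alkene attacks C5 with inversion and the enol carbon C10 traps the C9 cation, giving decalin A4.
- Merits: two rings, two C–C bonds and five stereocentres (C4, C5, C6, C9, C10) in one step, with C5 formed directly as the quaternary centre. The absolute configuration would come from a catalytic asymmetric epoxidation of an established kind. In enantiocontrol this road stands on firmer ground than the chosen key step.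
- Weak points: C8 of A4 is a bare methylene. The 8α-hydroxyl would need a late oxidation of an unactivated C–H next to a quaternary carbon with no handle. The 6β-alcohol is equatorial, so the 6β-chloride requires retention or a double inversion at a neopentylic centre. The trisubstituted epoxide needs defined geometry, and its allyl group can compete as a nucleophile.
- Comparison: the chosen plan sets against the shorter skeleton synthesis that its key step leaves a C7=C8 enone as the handle for C8, and that its 6α-alcohol needs a single inversion.

**Alternative 3: intramolecular Diels–Alder reaction of an acyclic trienal.**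
- Cut and key step: the C4–C9 and C1–C10 bonds. Trienal A5 would undergo a Me2AlCl-promoted endo cycloaddition of the C9=C10 enal onto the C1–C4 diene to give octalin A6.
- Merits: both rings and four stereocentres in one reliable pericyclic step. Ring A of A6 is complete apart from the chloride (C5 quaternary centre, C6 ketone, protected 8α-oxygen), which equals or betters the chosen route at that stage, and the C11 aldehyde is already present.
- Weak points: A5 must already contain the acyclic quaternary stereocentre C5 between a ketone and a dienyl group, and C8, both needing their own asymmetric synthesis. The dienophile is a β,β-disubstituted enal, sluggish and with uncertain facial control. After cycloaddition the alkene is at C2=C3 and C12 is a protected alcohol, so deprotection, oxidation to the ester and alkene migration into conjugation must be done while the epimerisable C10 aldehyde is carried or masked.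
- Comparison: the chosen plan sets against this a commercial arene as the source of ring A and a β-keto ester that puts C11 and the C1 oxygen in the right places for ring B.

Key step: step 7

Remark on the chemistry (assumptions):
- The sense of induction of the chiral iodoarene cannot be predicted for this substrate class. The precatalyst is available in both antipodes from the two lactic acid series, and the antipode that gives the (1R,8aR)-dienone 11 is used. It is made separately by the known two-step route from 2-iodoresorcinol and is not counted.
- Compounds 11–17 are drawn as the 10β keto tautomer. C10 is labile until step 16.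

## Steps

Step 1
Reactants: 1 2,6-dimethylbenzoic acid
Product: 2 2,6-dimethyl-3-nitrobenzoic acid
Conditions: HNO3, H2SO4, 0 °C
Reagents that add atoms: nitric acid, O[N+](=O)[O-]
Why: Electrophilic aromatic nitration; C3 is ortho to one methyl, para to the other and meta to the carboxyl group, so all three substituents direct there.

Step 2
Reactants: 2 2,6-dimethyl-3-nitrobenzoic acid
Product: 3 3-amino-2,6-dimethylbenzoic acid
Conditions: H2 (1 atm), 10% Pd/C, MeOH, rt
Reagents that add atoms: none
Why: Catalytic hydrogenation of a nitroarene to the aniline; no other reducible group is present.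

Step 3
Reactants: 3 3-amino-2,6-dimethylbenzoic acid
Product: 5 3-hydroxy-2,6-dimethylbenzoic acid, via arenediazonium hydrogensulfate 4 (not isolated)
Conditions: NaNO2, aq. H2SO4, 0–5 °C; then added to boiling aq. H2SO4
Reagents that add atoms: water, O
Why: Diazotisation and thermal hydrolysis of the diazonium salt; slow addition to hot acid keeps the diazonium concentration low and should suppress azo coupling with the phenol formed.

Step 4
Reactants: 5 3-hydroxy-2,6-dimethylbenzoic acid
Product: 6 3-(hydroxymethyl)-2,4-dimethylphenol
Conditions: LiAlH4, THF, reflux; aq. potassium sodium tartrate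
Reagents that add atoms: none
Why: Hydride reduction of the carboxylic acid to the benzylic alcohol; the doubly ortho-substituted acid is hindered towards external nucleophiles but should be reduced through its aluminium carboxylate, and the phenol is only deprotonated.

Step 5
Reactants: 6 3-(hydroxymethyl)-2,4-dimethylphenol
Product: 7 3-(bromomethyl)-2,4-dimethylphenol
Conditions: PBr3, CH2Cl2, 0 °C; used directly
Reagents that add atoms: phosphorus tribromide, BrP(Br)Br
Why: Bromide displaces the benzylic phosphite ester; any aryl phosphite hydrolyses on work-up, and a meta-hydroxybenzyl bromide cannot collapse to a quinone methide.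

Step 6
Reactants: 7 3-(bromomethyl)-2,4-dimethylphenol; 8 tert-butyl acetoacetate
Product: 10 tert-butyl 5-(3-hydroxy-2,6-dimethylphenyl)-3-oxopentanoate, via acetoacetate dianion 9 (not isolated)
Conditions: 8 (3 equiv), LiN(i-Pr)2 (6 equiv), THF, 0 °C; then 7, −78 to 0 °C; aq. NH4Cl
Reagents that add atoms: none
Why: γ-Alkylation of the acetoacetate dianion at its terminal carbanion; one of the three equivalents of dianion is spent on the phenol O–H, and the lithium phenoxide formed should be too poor a nucleophile at low temperature to compete for the benzylic bromide.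

Step 7
Reactants: 10 tert-butyl 5-(3-hydroxy-2,6-dimethylphenyl)-3-oxopentanoate
Product: 11 tert-butyl (1R,8aR)-5,8a-dimethyl-2,6-dioxo-1,2,3,4,6,8a-hexahydronaphthalene-1-carboxylate (dienone; C9 methyl β, C10 ester β)
Conditions: (R,R)-2,2'-[(2-iodo-1,3-phenylene)bis(oxy)]bis(N-mesitylpropanamide) or its antipode (10 mol %), mCPBA (1.3 equiv), CH2Cl2/(CF3)2CHOH, −20 °C
Reagents that add atoms: none
Why: Proposed new method: the iodoarene is oxidised by mCPBA to its trivalent-iodine form, ligand exchange with the phenol oxygen of 10 gives an aryloxy-iodane, and the enol carbon C10 of the tethered β-keto ester attacks the para carbon C9 as the aryl iodide leaves oxygen, forming C9–C10 and the cross-conjugated dienone. The closest known reaction types are the PhI(OAc)2-mediated dearomatisation of para-alkylphenols by tethered carbon nucleophiles and the chiral aryl iodide-catalysed dearomative spirocyclisation of phenols; a carbon nucleophile, a fused instead of a spiro ring and a 2,4-dimethylphenol have not been combined in an enantioselective version. Ring B closes in a 6-(enolendo)-exo-trig mode, since the C8=C9 π bond that is consumed lies outside the new ring. C9 is controlled by the chiral iodane, which has to stay bound to oxygen while the C–C bond forms; the weakly ionising solvent mixture and the low temperature are chosen to avoid a free phenoxenium ion. C10 is not controlled: it equilibrates through the enol to the equatorial β-ester and is erased in step 12. The step needs para over ortho attack; C9 and C5 are equally far from C10, but C9 carries the larger coefficient of the oxidised phenol, leads to the more stable cross-conjugated dienone, and C5 is shielded by the iodanyl group on the neighbouring oxygen. The C9 methyl blocks rearomatisation, and the tert-butyl ester offers the peracid no alkene.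

Step 8
Reactants: 11 dienone
Product: 12 tert-butyl 7α,8α-epoxy-5,9β-dimethyl-1,6-dioxooctal-4-ene-10β-carboxylate
Conditions: 30% aq. H2O2, NaOH, MeOH, 0 °C
Reagents that add atoms: hydrogen peroxide, OO
Why: Weitz–Scheffer nucleophilic epoxidation; hydroperoxide should add to the disubstituted C7=C8 arm and not to the tetrasubstituted C4=C5 arm, and to C8 anti to the C9 methyl, as steroidal 1,4-dien-3-ones give 1α,2α-epoxides. The β-keto ester sits as its enolate and the tert-butyl ester resists hydroxide.

Step 9
Reactants: 12 epoxy enone
Product: 13 tert-butyl 8α-hydroxy-5,9β-dimethyl-1,6-dioxooctal-4-ene-10β-carboxylate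
Conditions: SmI2 (2.2 equiv), THF/MeOH, −90 °C
Reagents that add atoms: none
Why: Electron transfer from divalent samarium to the epoxy ketone gives a ketyl that cleaves the C7–O bond; the C8–O bond is untouched, so the 8α configuration is kept. At this temperature the enone and the β-keto ester should not be reduced.

Step 10
Reactants: 13 hydroxy enone
Product: 14 tert-butyl 5,9β-dimethyl-1,6-dioxo-8α-(triethylsilyloxy)octal-4-ene-10β-carboxylate
Conditions: Et3SiCl, imidazole, DMF, 0 °C to rt
Reagents that add atoms: chlorotriethylsilane, CC[Si](Cl)(CC)CC
Why: Silylation of the secondary alcohol; the triethylsilyl group is small enough for the axial neopentylic hydroxyl, stable to base, hydride and lithium in ammonia, and is removed later by the same acid that cleaves the tert-butyl ester.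

Step 11
Reactants: 14 silyloxy enone; 15 allyl bromide
Product: 17 tert-butyl 5α-allyl-5β,9β-dimethyl-1,6-dioxo-8α-(triethylsilyloxy)-4α-H-decalin-10β-carboxylate, via dilithium bis-enolate 16 (not isolated)
Conditions: Li (2.2 equiv), NH3/THF, −78 °C; isoprene; then 15 (5 equiv), −78 to −33 °C; NH4Cl
Reagents that add atoms: none
Why: Dissolving-metal reductive alkylation of the enone; the acidic C10–H of the β-keto ester is the one proton equivalent that the C4 carbanion needs, so the β-keto ester ends as a stabilised enolate that lithium does not reduce and that is far less nucleophilic than the ketone enolate. Axial protonation at C4 anti to the C9 methyl gives the trans fusion, and allyl bromide enters C5 from the α face, avoiding the syn-axial C9 methyl, which leaves the C5 methyl β.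

Step 12
Reactants: 17 allylated diketo ester
Product: 19 tert-butyl 5α-allyl-5β,9β-dimethyl-6-oxo-8α-(triethylsilyloxy)-1-(trifluoromethylsulfonyloxy)-4α-H-octal-1(10)-ene-10-carboxylate, via sodium enolate 18 (not isolated)
Conditions: NaH (1.05 equiv), THF, 0 °C; then PhNTf2, 0 °C to rt
Reagents that add atoms: N-phenylbis(trifluoromethanesulfonimide), FC(F)(F)S(=O)(=O)N(c1ccccc1)S(=O)(=O)C(F)(F)F
Why: One equivalent of NaH deprotonates only the β-keto ester, and O-sulfonylation of its enolate gives the enol triflate; the C6 ketone is not enolised, and the labile C10 centre is deliberately erased.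

Step 13
Reactants: 19 enol triflate
Product: 20 10-tert-butyl 1-methyl 5α-allyl-5β,9β-dimethyl-6-oxo-8α-(triethylsilyloxy)-4α-H-octal-1(10)-ene-1,10-dicarboxylate
Conditions: Pd(OAc)2 (5 mol %), PPh3, CO (1 atm), Et3N, MeOH/DMF, 60 °C
Reagents that add atoms: carbon monoxide, [C-]#[O+]; methanol, CO
Why: Palladium-catalysed methoxycarbonylation of a vinyl triflate (oxidative addition to zerovalent palladium, CO insertion, methanolysis) installs C12; the ketone, the silyl ether and the terminal alkene should be tolerated.

Step 14
Reactants: 20 keto diester
Product: 21 10-tert-butyl 1-methyl 5α-allyl-6α-hydroxy-5β,9β-dimethyl-8α-(triethylsilyloxy)-4α-H-octal-1(10)-ene-1,10-dicarboxylate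
Conditions: LiBH(s-Bu)3 (L-Selectride), THF, −78 °C; AcOH at −78 °C, then aq. NH4Cl
Reagents that add atoms: none
Why: The bulky borohydride should attack the C6 ketone from the equatorial β direction, as in 4,4-dimethyl-3-keto terpenoids, and the α face is further closed by the syn-axial C8 silyloxy group, giving the axial 6α-alcohol. The fully substituted diester alkene is too hindered for conjugate reduction, and the cold acidic quench prevents silyl migration between the two syn-axial oxygens.

Step 15
Reactants: 21 6α-alcohol
Product: 22 10-tert-butyl 1-methyl 5α-allyl-6β-chloro-5β,9β-dimethyl-8α-(triethylsilyloxy)-4α-H-octal-1(10)-ene-1,10-dicarboxylate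
Conditions: PPh3, CCl4, ClCH2CH2Cl, 70 °C
Reagents that add atoms: carbon tetrachloride, ClC(Cl)(Cl)Cl
Why: Appel reaction; the alkoxyphosphonium salt of the axial alcohol is displaced by chloride with inversion to the equatorial 6β-chloride. Relief of the 1,3-diaxial oxygen–oxygen interaction helps departure, and the non-ionising medium is meant to suppress elimination and methyl migration.

Step 16
Reactants: 22 chloro diester
Product: 24 10-tert-butyl 1-methyl 5α-allyl-6β-chloro-5β,9β-dimethyl-8α-(triethylsilyloxy)-4α,10α-H-octal-1-ene-1,10β-dicarboxylate, via lithium dienolate 23 (not isolated)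
Conditions: LiN(i-Pr)2, DMPU, THF, −78 °C; then AcOH, −78 °C
Reagents that add atoms: none
Why: Deconjugative protonation; the amide base removes a C2 proton, γ to the tert-butyl ester, and the dienolate is protonated kinetically at its α-carbon C10 from the α face, anti to the C9 methyl. This places the alkene at C1=C2 in conjugation with the methyl ester and sets 10α-H, in analogy with the deconjugation of drimane 8-ene diesters; the equatorial chloride has no anti-periplanar hydrogen for elimination.

Step 17
Reactants: 24 deconjugated diester
Product: 25 5α-allyl-6β-chloro-8α-hydroxy-1-(methoxycarbonyl)-5β,9β-dimethyl-4α,10α-H-octal-1-ene-10β-carboxylic acid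
Conditions: CF3CO2H/CH2Cl2/H2O (10:30:1), 0 °C to rt
Reagents that add atoms: none
Why: Acidolysis cleaves the tert-butyl ester through the tert-butyl cation and hydrolyses the triethylsilyl ether; the methyl ester, the chloride and both alkenes should be inert. It is done before the acid-labile tertiary allylic alcohol is introduced.

Step 18
Reactants: 25 hydroxy acid
Product: 26 methyl 5α-allyl-6β-chloro-10β-(ethylsulfanylcarbonyl)-8α-hydroxy-5β,9β-dimethyl-4α,10α-H-octal-1-ene-1-carboxylate
Conditions: EtSH, EDC·HCl, DMAP (5 mol %), CH2Cl2, 0 °C
Reagents that add atoms: ethanethiol, CCS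
Why: Carbodiimide-mediated (Steglich-type) thioesterification; the thiol is nucleophilic enough for acyl transfer to outrun enolisation at C10, and the hindered axial C8 hydroxyl should not compete. A thioester is chosen because it can be taken to the aldehyde without a C11 alcohol, which would lactonise onto C12.

Step 19
Reactants: 26 thioester; 27 2-methylbut-3-en-2-ol
Product: 28 methyl 6β-chloro-10β-(ethylsulfanylcarbonyl)-8α-hydroxy-5α-[(E)-4-hydroxy-4-methylpent-2-en-1-yl]-5β,9β-dimethyl-4α,10α-H-octal-1-ene-1-carboxylate
Conditions: 27 (10 equiv), second-generation Hoveyda–Grubbs catalyst RuCl2(H2IMes)(=CH-C6H4-2-O-i-Pr) (5 mol %), CH2Cl2, 40 °C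
Reagents that add atoms: none
Why: Olefin cross-metathesis of the terminal allyl group with an excess of the hindered tertiary allylic alcohol, which homodimerises slowly; the E alkene is the thermodynamic product, and the trisubstituted, electron-poor ring alkene should not take part.

Step 20
Reactants: 28 thioester
Product: 29 methyl 6β-chloro-10β-formyl-8α-hydroxy-5α-[(E)-4-hydroxy-4-methylpent-2-en-1-yl]-5β,9β-dimethyl-4α,10α-H-octal-1-ene-1-carboxylate (target)
Conditions: Et3SiH, 10% Pd/C, acetone, rt
Reagents that add atoms: none
Why: Fukuyama reduction; the thioester C–S bond adds to palladium, the silane delivers hydride and reductive elimination gives the aldehyde under neutral conditions, so C10 should keep its configuration and no C11 alcohol is formed. The methyl ester, the alkyl chloride, the hindered alcohols and the non-terminal alkenes are expected to be tolerated.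

## Compound list

1 | 2,6-dimethylbenzoic acid | Cc1cccc(C)c1C(=O)O | starting material
2 | 2,6-dimethyl-3-nitrobenzoic acid | Cc1ccc([N+](=O)[O-])c(C)c1C(=O)O | intermediate
3 | 3-amino-2,6-dimethylbenzoic acid | Cc1ccc(N)c(C)c1C(=O)O | intermediate
4 | 3-carboxy-2,4-dimethylbenzenediazonium hydrogensulfate | Cc1ccc([N+]#N)c(C)c1C(=O)O.OS(=O)(=O)[O-] | intermediate (not isolated)
5 | 3-hydroxy-2,6-dimethylbenzoic acid | Cc1ccc(O)c(C)c1C(=O)O | intermediate
6 | 3-(hydroxymethyl)-2,4-dimethylphenol | Cc1ccc(O)c(C)c1CO | intermediate
7 | 3-(bromomethyl)-2,4-dimethylphenol | Cc1ccc(O)c(C)c1CBr | intermediate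
8 | tert-butyl acetoacetate (tert-butyl 3-oxobutanoate) | CC(=O)CC(=O)OC(C)(C)C | starting material
9 | dilithium dianion of tert-butyl acetoacetate | C=C([O-])C=C([O-])OC(C)(C)C.[Li+].[Li+] | intermediate (not isolated)
10 | tert-butyl 5-(3-hydroxy-2,6-dimethylphenyl)-3-oxopentanoate | CC(C)(C)OC(=O)CC(=O)CCc1c(C)ccc(O)c1C | intermediate
11 | tert-butyl (1R,8aR)-5,8a-dimethyl-2,6-dioxo-1,2,3,4,6,8a-hexahydronaphthalene-1-carboxylate | CC(C)(C)OC(=O)[C@H]1C(=O)CCC2=C(C)C(=O)C=C[C@]12C | intermediate
12 | tert-butyl 7α,8α-epoxy-5,9β-dimethyl-1,6-dioxooctal-4-ene-10β-carboxylate | CC(C)(C)OC(=O)[C@H]1C(=O)CCC2=C(C)C(=O)[C@@H]3O[C@@H]3[C@]12C | intermediate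
13 | tert-butyl 8α-hydroxy-5,9β-dimethyl-1,6-dioxooctal-4-ene-10β-carboxylate | CC(C)(C)OC(=O)[C@H]1C(=O)CCC2=C(C)C(=O)C[C@H](O)[C@]12C | intermediate
14 | tert-butyl 5,9β-dimethyl-1,6-dioxo-8α-(triethylsilyloxy)octal-4-ene-10β-carboxylate | CC(C)(C)OC(=O)[C@H]1C(=O)CCC2=C(C)C(=O)C[C@H](O[Si](CC)(CC)CC)[C@]12C | intermediate
15 | allyl bromide | C=CCBr | starting material
16 | dilithium bis-enolate (C5=C6 enolate and C1=C10 enolate, 4α-H) | [Li+].[Li+].CC(C)(C)OC(=O)C1=C([O-])CC[C@H]2C(C)=C([O-])C[C@H](O[Si](CC)(CC)CC)[C@]12C | intermediate (not isolated)
17 | tert-butyl 5α-allyl-5β,9β-dimethyl-1,6-dioxo-8α-(triethylsilyloxy)-4α-H-decalin-10β-carboxylate | CC(C)(C)OC(=O)[C@H]1C(=O)CC[C@H]2[C@](C)(CC=C)C(=O)C[C@H](O[Si](CC)(CC)CC)[C@]12C | intermediate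
18 | sodium enolate of 17 (C1=C10) | [Na+].CC(C)(C)OC(=O)C1=C([O-])CC[C@H]2[C@](C)(CC=C)C(=O)C[C@H](O[Si](CC)(CC)CC)[C@]12C | intermediate (not isolated)
19 | tert-butyl 5α-allyl-5β,9β-dimethyl-6-oxo-8α-(triethylsilyloxy)-1-(trifluoromethylsulfonyloxy)-4α-H-octal-1(10)-ene-10-carboxylate | CC(C)(C)OC(=O)C1=C(OS(=O)(=O)C(F)(F)F)CC[C@H]2[C@](C)(CC=C)C(=O)C[C@H](O[Si](CC)(CC)CC)[C@]12C | intermediate
20 | 10-tert-butyl 1-methyl 5α-allyl-5β,9β-dimethyl-6-oxo-8α-(triethylsilyloxy)-4α-H-octal-1(10)-ene-1,10-dicarboxylate | CC(C)(C)OC(=O)C1=C(C(=O)OC)CC[C@H]2[C@](C)(CC=C)C(=O)C[C@H](O[Si](CC)(CC)CC)[C@]12C | intermediate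
21 | 10-tert-butyl 1-methyl 5α-allyl-6α-hydroxy-5β,9β-dimethyl-8α-(triethylsilyloxy)-4α-H-octal-1(10)-ene-1,10-dicarboxylate | CC(C)(C)OC(=O)C1=C(C(=O)OC)CC[C@H]2[C@](C)(CC=C)[C@H](O)C[C@H](O[Si](CC)(CC)CC)[C@]12C | intermediate
22 | 10-tert-butyl 1-methyl 5α-allyl-6β-chloro-5β,9β-dimethyl-8α-(triethylsilyloxy)-4α-H-octal-1(10)-ene-1,10-dicarboxylate | CC(C)(C)OC(=O)C1=C(C(=O)OC)CC[C@H]2[C@](C)(CC=C)[C@@H](Cl)C[C@H](O[Si](CC)(CC)CC)[C@]12C | intermediate
23 | lithium dienolate of 22 (C11=C10, C1=C2) | [Li+].CC(C)(C)OC([O-])=C1C(C(=O)OC)=CC[C@H]2[C@](C)(CC=C)[C@@H](Cl)C[C@H](O[Si](CC)(CC)CC)[C@]12C | intermediate (not isolated)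
24 | 10-tert-butyl 1-methyl 5α-allyl-6β-chloro-5β,9β-dimethyl-8α-(triethylsilyloxy)-4α,10α-H-octal-1-ene-1,10β-dicarboxylate | CC(C)(C)OC(=O)[C@H]1C(C(=O)OC)=CC[C@H]2[C@](C)(CC=C)[C@@H](Cl)C[C@H](O[Si](CC)(CC)CC)[C@]12C | intermediate
25 | 5α-allyl-6β-chloro-8α-hydroxy-1-(methoxycarbonyl)-5β,9β-dimethyl-4α,10α-H-octal-1-ene-10β-carboxylic acid | OC(=O)[C@H]1C(C(=O)OC)=CC[C@H]2[C@](C)(CC=C)[C@@H](Cl)C[C@H](O)[C@]12C | intermediate
26 | methyl 5α-allyl-6β-chloro-10β-(ethylsulfanylcarbonyl)-8α-hydroxy-5β,9β-dimethyl-4α,10α-H-octal-1-ene-1-carboxylate | CCSC(=O)[C@H]1C(C(=O)OC)=CC[C@H]2[C@](C)(CC=C)[C@@H](Cl)C[C@H](O)[C@]12C | intermediate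
27 | 2-methylbut-3-en-2-ol | C=CC(C)(C)O | starting material
28 | methyl 6β-chloro-10β-(ethylsulfanylcarbonyl)-8α-hydroxy-5α-[(E)-4-hydroxy-4-methylpent-2-en-1-yl]-5β,9β-dimethyl-4α,10α-H-octal-1-ene-1-carboxylate | CCSC(=O)[C@H]1C(C(=O)OC)=CC[C@H]2[C@](C)(C/C=C/C(C)(C)O)[C@@H](Cl)C[C@H](O)[C@]12C | intermediate
29 | methyl 6β-chloro-10β-formyl-8α-hydroxy-5α-[(E)-4-hydroxy-4-methylpent-2-en-1-yl]-5β,9β-dimethyl-4α,10α-H-octal-1-ene-1-carboxylate (CNP0167913.1) | COC(=O)C1=CC[C@H]2[C@](C)(C/C=C/C(C)(C)O)[C@@H](Cl)C[C@H](O)[C@]2(C)[C@H]1C=O | target

## Step count and least certain steps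

Total: 20 steps. Longest linear sequence: 20 steps, from 1 to 29; compounds 8, 15 and 27 are commercial and enter directly.

**Step 7 (key step; new in its enantioselective form).** The likely failures are erosion of enantioselectivity when the aryloxy-iodane ionises to a free phenoxenium ion before the C–C bond forms, competing attack at the ortho carbon C5, and oxidation of the enol by the peracid. The fallback uses known chemistry. From 10, stoichiometric PhI(OAc)2 in (CF3)2CHOH at 0 °C, the established racemic dearomatisation of para-alkylphenols by tethered carbon nucleophiles, gives the racemic dienone F1. Its enantiomers are separated by preparative chromatography on a chiral stationary phase, and the (1R,8aR) enantiomer is 11, where the route resumes.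

**Step 15.** The likely failures are elimination of the activated axial oxygen with the anti-periplanar axial C7 hydrogen, a 1,2-shift of the anti-periplanar C5 methyl if the C–O bond ionises, or no displacement at the neopentylic carbon. In the fallback, activation and displacement are separated. From 21, ClCH2SO2Cl and pyridine give the isolated chloromethanesulfonate F2, a neutral sulfonate that is then displaced by LiCl in DMF with inversion, returning to 22.

**Step 11.** The likely failures are allylation of the β-keto ester enolate at C10 or at oxygen, proton exchange between enolates leading to alkylation at C7 or double alkylation, and β-elimination of the silyloxy group. The fallback masks ring B by a redox detour. From 14, NaBH4 in MeOH at −20 °C reduces only the saturated C1 ketone to the β-hydroxy ester F3 (either C1 epimer serves). The same lithium–ammonia and allyl bromide 15 protocol, now with no stabilised enolate in the molecule, gives the allylated hydroxy ester F4, and Dess–Martin periodinane restores the C1 ketone, returning to 17.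

**Step 16.** The likely failures are protonation of the dienolate at C2 (back to 22), protonation of C10 from the β face, or attack of the amide base on the methyl ester. The fallback changes the species that is protonated. From 22, CF3CO2H/CH2Cl2/H2O first gives the conjugated hydroxy acid F5. Its polyanion, formed with LiN(i-Pr)2 (3.3 equiv) at −78 °C, is a carboxylic acid dienediolate, a class that protonates at the α-carbon with high regioselectivity, and it should give 25 directly, the route resuming at step 18.

**Step 8.** The likely failures are loss of facial selectivity, because the C10 ester of the enolate lies near the α face of C8, and oxidative degradation of the β-keto ester. The fallback replaces substrate control by ligand control and bypasses steps 8 and 9. From 11, copper-catalysed conjugate borylation (CuCl, NaOt-Bu, the matching enantiomer of BINAP, B2pin2, MeOH, THF) puts boron on C8 of the less substituted enone arm to give the β-boryl ketone F6. NaBO3 oxidises the C–B bond with retention to 13.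

**Step 6.** The likely failure is benzylation of the phenoxide, with oligomerisation of 7, in competition with the dianion. The fallback protects the phenol. From 7, TBSOTf and 2,6-lutidine at −78 °C give the aryl silyl ether F7. Alkylation of dianion 9 (1.2 equiv) gives the silyl-protected keto ester F8, and Bu4NF buffered with AcOH returns to 10.

## Further compounds

F1 | step 7 | racemic tert-butyl 5,8a-dimethyl-2,6-dioxo-1,2,3,4,6,8a-hexahydronaphthalene-1-carboxylate | CC(C)(C)OC(=O)C1C(=O)CCC2=C(C)C(=O)C=CC12C
F2 | step 15 | 10-tert-butyl 1-methyl 5α-allyl-6α-(chloromethylsulfonyloxy)-5β,9β-dimethyl-8α-(triethylsilyloxy)-4α-H-octal-1(10)-ene-1,10-dicarboxylate | CC(C)(C)OC(=O)C1=C(C(=O)OC)CC[C@H]2[C@](C)(CC=C)[C@H](OS(=O)(=O)CCl)C[C@H](O[Si](CC)(CC)CC)[C@]12C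
F3 | step 11 | tert-butyl 1-hydroxy-5,9β-dimethyl-6-oxo-8α-(triethylsilyloxy)octal-4-ene-10β-carboxylate (C1 epimers) | CC(C)(C)OC(=O)[C@H]1C(O)CCC2=C(C)C(=O)C[C@H](O[Si](CC)(CC)CC)[C@]12C
F4 | step 11 | tert-butyl 5α-allyl-1-hydroxy-5β,9β-dimethyl-6-oxo-8α-(triethylsilyloxy)-4α-H-decalin-10β-carboxylate (C1 epimers) | CC(C)(C)OC(=O)[C@H]1C(O)CC[C@H]2[C@](C)(CC=C)C(=O)C[C@H](O[Si](CC)(CC)CC)[C@]12C
F5 | step 16 | 5α-allyl-6β-chloro-8α-hydroxy-1-(methoxycarbonyl)-5β,9β-dimethyl-4α-H-octal-1(10)-ene-10-carboxylic acid | OC(=O)C1=C(C(=O)OC)CC[C@H]2[C@](C)(CC=C)[C@@H](Cl)C[C@H](O)[C@]12C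
F6 | step 8 | tert-butyl 5,9β-dimethyl-1,6-dioxo-8α-(4,4,5,5-tetramethyl-1,3,2-dioxaborolan-2-yl)octal-4-ene-10β-carboxylate | CC(C)(C)OC(=O)[C@H]1C(=O)CCC2=C(C)C(=O)C[C@H](B3OC(C)(C)C(C)(C)O3)[C@]12C
F7 | step 6 | [3-(bromomethyl)-2,4-dimethylphenoxy](tert-butyl)dimethylsilane | Cc1ccc(O[Si](C)(C)C(C)(C)C)c(C)c1CBr
F8 | step 6 | tert-butyl 5-[3-(tert-butyldimethylsilyloxy)-2,6-dimethylphenyl]-3-oxopentanoate | CC(C)(C)OC(=O)CC(=O)CCc1c(C)ccc(O[Si](C)(C)C(C)(C)C)c1C
A1 | alternative 1 | ten-membered epoxy diene with trans C8–C9 epoxide, (E)-C4=C5 alkene and C1=C2 enoate | COC(=O)/C1=C/C/C=C(\C)CC[C@H]2O[C@]2(C)[C@H]1CO[Si](C)(C)C(C)(C)C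
A2 | alternative 1 | 8β-hydroxy trans-octalin ester | COC(=O)C1=CC[C@H]2C(C)=CC[C@@H](O)[C@]2(C)[C@H]1CO[Si](C)(C)C(C)(C)C
A3 | alternative 2 | acyclic C5–C6 epoxy (E)-C4=C9 diene allyl β-keto ester | C=CCOC(=O)CC(=O)CC/C=C(\C)CC[C@@H]1O[C@@]1(C)CC=C
A4 | alternative 2 | 6β-hydroxy trans-decalin β-keto ester | O=C1CC[C@H]2[C@](C)(CC=C)[C@@H](O)CC[C@]2(C)[C@H]1C(=O)OCC=C
A5 | alternative 3 | acyclic (E,E)-dienyl ketone (E)-enal with C5 and C8 stereocentres | COc1ccc(COC/C=C/C=C/[C@](C)(CC=C)C(=O)C[C@H](O[Si](C)(C)C(C)(C)C)/C(C)=C/C=O)cc1
A6 | alternative 3 | trans-fused octalin aldehyde | COc1ccc(COC[C@H]2C=C[C@H]3[C@](C)(CC=C)C(=O)C[C@H](O[Si](C)(C)C(C)(C)C)[C@]3(C)[C@H]2C=O)cc1
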